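**Retrosynthetic overview**
- Endgame: the angelate at O3 and the free C18 alcohol are revealed last; the C8 exocyclic methylene is taken back to a C8 ketone, and H9 to a C9 allyl ester that serves as a removable activating group.
- Key disconnection C9–C11: the C9 carbanion of the ring-B β-keto allyl ester adds 1,6 to 4-vinylfuran-2(5H)-one. This delivers C11–C16 with the furanone ring intact and makes C9 quaternary next to the quaternary C10.
- Enabling feature: C9 sits in ring B between C10 and C8 (a masked ketone), and C11 is the δ-carbon of the dienoate O=C15–C14=C13–C12=C11 that the butenolide forms once C11=C12 is unsaturated.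
- Ring order: oxirane (temporary, fixes C3 and C4), then ring A and ring B in one epoxide-initiated cation–olefin cascade of an acyclic (E)-polyene β-keto ester made from geranyl acetate; the furanone ring is bought and only vinylated.

Key step: step 9

Remark: labdane locants are used for all decalin compounds (C18 = oxygenated carbon on C4, C19/C20 = methyls on C4/C10); α and β mean below and above the decalin drawn with C20 down, so the target has C20, C19, O3 and the C9 side chain α and H5, H9 and C18 β.

**Step 1**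
Reactants: 1 geranyl acetate
Product: 2 (2E,6E)-8-hydroxy-3,7-dimethylocta-2,6-dien-1-yl acetate
Conditions: SeO2 (10 mol %), tBuOOH, salicylic acid (cat.), CH2Cl2, rt
Reagents that add atoms: tert-butyl hydroperoxide, CC(C)(C)OO
Why: Selenium dioxide catalysed allylic oxidation (ene reaction then [2,3]-shift) attacks the (E)-methyl of the electron-rich terminal alkene and should leave the acetate-deactivated alkene untouched, giving the (E)-allylic alcohol.

**Step 2**
Reactants: 2 8-hydroxygeranyl acetate
Product: 3 (2E)-5-[(2R,3R)-3-(hydroxymethyl)-3-methyloxiran-2-yl]-3-methylpent-2-en-1-yl acetate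
Conditions: Ti(OiPr)4 (10 mol %), D-(−)-diethyl tartrate (12 mol %), tBuOOH, 4 Å MS, CH2Cl2, −20 °C
Reagents that add atoms: tert-butyl hydroperoxide, CC(C)(C)OO
Why: Sharpless asymmetric epoxidation of an (E)-2-methyl allylic alcohol, in which the D-(−)-tartrate complex should deliver oxygen to the face that gives the (2R,3R)-oxirane, whose CH carbon becomes C3 (retained) and whose quaternary carbon becomes C4 (after inversion).

**Step 3**
Reactants: 3 epoxy alcohol
Product: 4 (2E)-5-[(2R,3R)-3-({[tert-butyl(diphenyl)silyl]oxy}methyl)-3-methyloxiran-2-yl]-3-methylpent-2-en-1-yl acetate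
Conditions: TBDPSCl, imidazole, CH2Cl2, 0 °C to rt
Reagents that add atoms: tert-butyl(chloro)diphenylsilane, CC(C)(C)[Si](Cl)(c1ccccc1)c1ccccc1
Why: Imidazole-mediated silylation of the only free hydroxyl gives a Lewis-acid-stable ether that keeps O18 distinct from O3 until the last step.

**Step 4**
Reactants: 4 silyl ether acetate
Product: 5 (2E)-5-[(2R,3R)-3-({[tert-butyl(diphenyl)silyl]oxy}methyl)-3-methyloxiran-2-yl]-3-methylpent-2-en-1-ol
Conditions: K2CO3 (0.2 equiv), MeOH, 0 °C
Reagents that add atoms: none
Why: Base-catalysed transesterification removes the acetate while the trisubstituted oxirane and the hindered silyl ether should be inert to catalytic methoxide at 0 °C.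

**Step 5**
Reactants: 5 allylic alcohol
Product: 6 {[(2R,3R)-3-[(3E)-5-bromo-3-methylpent-3-en-1-yl]-2-methyloxiran-2-yl]methoxy}(tert-butyl)diphenylsilane
Conditions: CBr4, PPh3, CH2Cl2, −20 to 0 °C
Reagents that add atoms: carbon tetrabromide, BrC(Br)(Br)Br
Why: The Appel reaction converts the primary allylic alcohol to the bromide by SN2 displacement under neutral conditions, so the (E)-alkene and the oxirane should survive.

**Step 6**
Reactants: 6 allylic bromide; 7 allyl acetoacetate (prop-2-en-1-yl 3-oxobutanoate)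
Product: 9 allyl (6E)-9-[(2R,3R)-3-({[tert-butyl(diphenyl)silyl]oxy}methyl)-3-methyloxiran-2-yl]-7-methyl-3-oxonon-6-enoate, via sodium lithium dianion of allyl acetoacetate 8 (not isolated)
Conditions: 7, NaH, THF, 0 °C; n-BuLi, 0 °C; then 6, 0 °C; AcOH
Reagents that add atoms: none
Why: γ-Alkylation of the acetoacetate dianion, in which the more basic terminal carbanion displaces the primary allylic bromide much faster than it opens the trisubstituted oxirane; this joins C6 to C7 and installs the C8 carbonyl and the activated C9.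

**Step 7**
Reactants: 9 acyclic epoxy β-keto ester
Product: 10 allyl (1S,4aS,5S,6R,8aR)-5-({[tert-butyl(diphenyl)silyl]oxy}methyl)-6-hydroxy-5,8a-dimethyl-2-oxodecahydronaphthalene-1-carboxylate (trans-decalin; 3α-OH, 4β-CH2OSi, 4α-CH3, 5β-H, 10α-CH3, 9α-ester)
Conditions: SnCl4 (2 equiv), CH2Cl2, −78 °C; aq. NaHCO3
Reagents that add atoms: none
Why: Epoxide-initiated cation–olefin bicyclisation terminated by C-attack of the tin-chelated β-keto ester enol: in the chair–chair array the C5=C10 alkene opens the oxirane at C4 anti to oxygen (inversion, so CH3 axial and CH2OSi equatorial, O3 retained and equatorial), the (E)-alkene gives the trans ring fusion, and the C9 ester settles equatorial by enolisation.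

**Step 8**
Reactants: 11 4-bromofuran-2(5H)-one; 12 tributyl(vinyl)stannane
Product: 13 4-vinylfuran-2(5H)-one
Conditions: Pd(PPh3)4 (5 mol %), BHT (cat.), toluene, 80 °C; used at once
Reagents that add atoms: none
Why: Stille coupling at the vinylogous acyl bromide proceeds under neutral conditions that spare the base-sensitive butenolide, and immediate use should limit Diels–Alder dimerisation of the diene.

**Step 9**
Reactants: 10 bicyclic β-keto allyl ester; 13 4-vinylfuran-2(5H)-one
Product: 14 allyl (1S,4aS,5S,6R,8aR)-5-({[tert-butyl(diphenyl)silyl]oxy}methyl)-6-hydroxy-5,8a-dimethyl-2-oxo-1-[2-(5-oxo-2,5-dihydrofuran-3-yl)ethyl]decahydronaphthalene-1-carboxylate (side chain β and axial, ester α and equatorial at C9)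
Conditions: 13 (2 equiv), Cs2CO3 (0.3 equiv), MeCN, 0 °C to rt; AcOH
Reagents that add atoms: none
Why: Cs2CO3 deprotonates only the doubly activated C9–H of 10 (the γ-CH2 of 13 is far less acidic), and the soft enolate adds to the unsubstituted δ-carbon C11 of the dienoate of 13; the dienolate formed is protonated by the next molecule of 10 and ends, after base-mediated reconjugation, as the conjugated butenolide, so the base is catalytic. The closest known reaction type is the vinylogous Michael (1,6-conjugate) addition of β-keto esters and malonates to δ-unsubstituted 2,4-dienoates, used here as a fragment union that creates a quaternary carbon next to the quaternary C10. No ring is closed. The new stereocenter C9 is controlled by the axial C20 methyl on the α face, which sends C11 to the β face; this center is temporary and is reset in step 10, so its selectivity is not critical. The step needs C- over O-alkylation, 1,6- over 1,4-addition and mono-addition; these should be secured by the reversibility of O-addition, the fully substituted and shielded β-carbon C13 of 13, and the absence of a second acidic hydrogen at C9 in 14. The free C3 hydroxyl and the silyl ether should be inert to the carbonate base.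

**Step 10**
Reactants: 14 quaternary β-keto allyl ester
Product: 16 4-{2-[(1S,4aS,5S,6R,8aR)-5-({[tert-butyl(diphenyl)silyl]oxy}methyl)-6-hydroxy-5,8a-dimethyl-2-oxodecahydronaphthalen-1-yl]ethyl}furan-2(5H)-one (side chain α and equatorial, H9 β), via β-keto acid 15 (not isolated)
Conditions: Pd(OAc)2 (5 mol %), PPh3 (15 mol %), HCO2H, Et3N, THF, rt then 45 °C
Reagents that add atoms: none
Why: Tsuji deallylation–decarboxylation with formate as hydride donor: zerovalent palladium ionises the allyl ester much faster than the conjugated lactone, the β-keto acid loses CO2, and the enol is protonated on the β face anti to the axial C20 (and equilibrates under Et3N), so the side chain should end equatorial (α) as in the target.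

**Step 11**
Reactants: 16 C8 ketone
Product: 17 4-{2-[(1R,4aS,5S,6R,8aS)-5-({[tert-butyl(diphenyl)silyl]oxy}methyl)-6-hydroxy-5,8a-dimethyl-2-methylidenedecahydronaphthalen-1-yl]ethyl}furan-2(5H)-one
Conditions: Zn, CH2Br2, TiCl4 (reagent pre-formed in THF, excess), CH2Cl2, 0 °C to rt
Reagents that add atoms: dibromomethane, BrCBr
Why: Takai–Lombardo methylenation, whose non-basic CH2(ZnBr)2/TiCl4 reagent olefinates ketones far faster than lactones and does not enolise C9, so the configuration set in step 10 should be kept.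

**Step 12**
Reactants: 17 C3 alcohol; 18 angelic acid [(2Z)-2-methylbut-2-enoic acid]
Product: 20 (1S,2R,4aS,5R,8aS)-1-({[tert-butyl(diphenyl)silyl]oxy}methyl)-1,4a-dimethyl-6-methylidene-5-[2-(5-oxo-2,5-dihydrofuran-3-yl)ethyl]decahydronaphthalen-2-yl (2Z)-2-methylbut-2-enoate, via angelic 2,4,6-trichlorobenzoic anhydride 19 (not isolated)
Conditions: 18, 2,4,6-trichlorobenzoyl chloride, Et3N, toluene, rt; then 17, 80 °C (no DMAP)
Reagents that add atoms: none
Why: Yamaguchi esterification through the pre-formed mixed anhydride without a nucleophilic catalyst, conditions under which angelates are known to form without isomerisation to the tiglate; the C3 hydroxyl is the only free OH and attacks the less hindered angeloyl carbonyl.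

**Step 13**
Reactants: 20 silyl-protected angelate
Product: 21 (1S,2R,4aS,5R,8aS)-1-(hydroxymethyl)-1,4a-dimethyl-6-methylidene-5-[2-(5-oxo-2,5-dihydrofuran-3-yl)ethyl]decahydronaphthalen-2-yl (2Z)-2-methylbut-2-enoate (target)
Conditions: HF·pyridine, pyridine, THF, 0 °C to rt
Reagents that add atoms: none
Why: Fluoride desilylation under mildly acidic buffering cleaves only the Si–O bond and should avoid the base-induced 1,3-acyl shift from O3 to O18, angelate isomerisation and butenolide opening.

**Compound list**
1 | geranyl acetate, (2E)-3,7-dimethylocta-2,6-dien-1-yl acetate | CC(=O)OC/C=C(\C)CCC=C(C)C | starting material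
2 | (2E,6E)-8-hydroxy-3,7-dimethylocta-2,6-dien-1-yl acetate | CC(=O)OC/C=C(\C)CC/C=C(\C)CO | intermediate
3 | (2E)-5-[(2R,3R)-3-(hydroxymethyl)-3-methyloxiran-2-yl]-3-methylpent-2-en-1-yl acetate | CC(=O)OC/C=C(\C)CC[C@H]1O[C@]1(C)CO | intermediate
4 | (2E)-5-[(2R,3R)-3-({[tert-butyl(diphenyl)silyl]oxy}methyl)-3-methyloxiran-2-yl]-3-methylpent-2-en-1-yl acetate | CC(=O)OC/C=C(\C)CC[C@H]1O[C@]1(C)CO[Si](c1ccccc1)(c1ccccc1)C(C)(C)C | intermediate
5 | (2E)-5-[(2R,3R)-3-({[tert-butyl(diphenyl)silyl]oxy}methyl)-3-methyloxiran-2-yl]-3-methylpent-2-en-1-ol | OC/C=C(\C)CC[C@H]1O[C@]1(C)CO[Si](c1ccccc1)(c1ccccc1)C(C)(C)C | intermediate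
6 | {[(2R,3R)-3-[(3E)-5-bromo-3-methylpent-3-en-1-yl]-2-methyloxiran-2-yl]methoxy}(tert-butyl)diphenylsilane | BrC/C=C(\C)CC[C@H]1O[C@]1(C)CO[Si](c1ccccc1)(c1ccccc1)C(C)(C)C | intermediate
7 | allyl acetoacetate (prop-2-en-1-yl 3-oxobutanoate) | CC(=O)CC(=O)OCC=C | starting material
8 | sodium lithium dianion of allyl acetoacetate (not isolated) | [Li+].[Na+].[CH2-]C(=O)[CH-]C(=O)OCC=C | intermediate
9 | allyl (6E)-9-[(2R,3R)-3-({[tert-butyl(diphenyl)silyl]oxy}methyl)-3-methyloxiran-2-yl]-7-methyl-3-oxonon-6-enoate | C=CCOC(=O)CC(=O)CC/C=C(\C)CC[C@H]1O[C@]1(C)CO[Si](c1ccccc1)(c1ccccc1)C(C)(C)C | intermediate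
10 | allyl (1S,4aS,5S,6R,8aR)-5-({[tert-butyl(diphenyl)silyl]oxy}methyl)-6-hydroxy-5,8a-dimethyl-2-oxodecahydronaphthalene-1-carboxylate | O=C1CC[C@H]2[C@@](C)(CC[C@@H](O)[C@]2(C)CO[Si](c3ccccc3)(c3ccccc3)C(C)(C)C)[C@@H]1C(=O)OCC=C | intermediate
11 | 4-bromofuran-2(5H)-one | O=C1C=C(Br)CO1 | starting material
12 | tributyl(vinyl)stannane | C=C[Sn](CCCC)(CCCC)CCCC | starting material
13 | 4-vinylfuran-2(5H)-one | C=CC1=CC(=O)OC1 | intermediate
14 | allyl (1S,4aS,5S,6R,8aR)-5-({[tert-butyl(diphenyl)silyl]oxy}methyl)-6-hydroxy-5,8a-dimethyl-2-oxo-1-[2-(5-oxo-2,5-dihydrofuran-3-yl)ethyl]decahydronaphthalene-1-carboxylate | O=C1CC[C@H]2[C@@](C)(CC[C@@H](O)[C@]2(C)CO[Si](c3ccccc3)(c3ccccc3)C(C)(C)C)[C@]1(CCC1=CC(=O)OC1)C(=O)OCC=C | intermediate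
15 | (1S,4aS,5S,6R,8aR)-5-({[tert-butyl(diphenyl)silyl]oxy}methyl)-6-hydroxy-5,8a-dimethyl-2-oxo-1-[2-(5-oxo-2,5-dihydrofuran-3-yl)ethyl]decahydronaphthalene-1-carboxylic acid (not isolated) | O=C1CC[C@H]2[C@@](C)(CC[C@@H](O)[C@]2(C)CO[Si](c3ccccc3)(c3ccccc3)C(C)(C)C)[C@]1(CCC1=CC(=O)OC1)C(=O)O | intermediate
16 | 4-{2-[(1S,4aS,5S,6R,8aR)-5-({[tert-butyl(diphenyl)silyl]oxy}methyl)-6-hydroxy-5,8a-dimethyl-2-oxodecahydronaphthalen-1-yl]ethyl}furan-2(5H)-one | O=C1CC[C@H]2[C@@](C)(CC[C@@H](O)[C@]2(C)CO[Si](c3ccccc3)(c3ccccc3)C(C)(C)C)[C@@H]1CCC1=CC(=O)OC1 | intermediate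
17 | 4-{2-[(1R,4aS,5S,6R,8aS)-5-({[tert-butyl(diphenyl)silyl]oxy}methyl)-6-hydroxy-5,8a-dimethyl-2-methylidenedecahydronaphthalen-1-yl]ethyl}furan-2(5H)-one | C=C1CC[C@H]2[C@@](C)(CC[C@@H](O)[C@]2(C)CO[Si](c3ccccc3)(c3ccccc3)C(C)(C)C)[C@@H]1CCC1=CC(=O)OC1 | intermediate
18 | angelic acid, (2Z)-2-methylbut-2-enoic acid | C/C=C(/C)C(=O)O | starting material
19 | angelic 2,4,6-trichlorobenzoic anhydride (not isolated) | C/C=C(/C)C(=O)OC(=O)c1c(Cl)cc(Cl)cc1Cl | intermediate
20 | (1S,2R,4aS,5R,8aS)-1-({[tert-butyl(diphenyl)silyl]oxy}methyl)-1,4a-dimethyl-6-methylidene-5-[2-(5-oxo-2,5-dihydrofuran-3-yl)ethyl]decahydronaphthalen-2-yl (2Z)-2-methylbut-2-enoate | C=C1CC[C@H]2[C@@](C)(CC[C@@H](OC(=O)/C(C)=C\C)[C@]2(C)CO[Si](c3ccccc3)(c3ccccc3)C(C)(C)C)[C@@H]1CCC1=CC(=O)OC1 | intermediate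
21 | (1S,2R,4aS,5R,8aS)-1-(hydroxymethyl)-1,4a-dimethyl-6-methylidene-5-[2-(5-oxo-2,5-dihydrofuran-3-yl)ethyl]decahydronaphthalen-2-yl (2Z)-2-methylbut-2-enoate | C=C1CC[C@H]2[C@@](C)(CC[C@@H](OC(=O)/C(C)=C\C)[C@]2(C)CO)[C@@H]1CCC1=CC(=O)OC1 | target

**Step count and risks**
Total step count: 13. Longest linear sequence: 12 steps (steps 1–7 and 9–13, from geranyl acetate); step 8 is the one-step side branch.

Three steps most likely to fail:

1. Step 7. The silyloxymethyl group withdraws electron density from C4, so the oxirane may ionise slowly or at the wrong carbon, undergo a hydride shift before the alkene engages, or the cascade may end by O- rather than C-attack. The fallback sets out from 9 and returns at 10. It changes the terminating nucleophile from a Lewis-acid-bound dicarbonyl to a discrete enol silane and frees the Lewis acid for the oxirane. Silylation of 9 (TBSOTf, Et3N, CH2Cl2, −78 °C) should give the (Z)-tert-butyldimethylsilyl enol ether F1. Treatment with MeAlCl2 (CH2Cl2, −94 °C), the usual promoter for enol-silane-terminated oxirane polyene cyclisations, should close ring A and ring B through the same chair–chair array and give 10 after loss of the silyl group on work-up.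

2. Step 9. Bond formation between the neopentyl-type enolate carbon C9 and the acceptor may be too slow, so that base-induced oligomerisation of the vinyl butenolide or retro-Claisen cleavage of the adduct takes over. The fallback sets out from 9 and returns at 14. It forms the C9–C11 bond before the rings exist. The unhindered acyclic keto ester 9 is added to 13 (Cs2CO3 cat., MeCN) to give the acyclic 1,6-adduct F2 (both C9 epimers serve). SnCl4 cyclisation as in step 7 then builds ring A, ring B and the quaternary C9 in one cation–olefin event; the chelated (Z)-enol should place the ester equatorial and the side chain axial, which is 14.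

3. Step 12. Acylation of the hindered equatorial C3 hydroxyl next to the quaternary C4 may be slow, and prolonged heating may isomerise the angeloyl unit to the tigloyl unit. The fallback sets out from 17 and returns at 20. It builds the (Z)-alkene on the molecule instead of transferring it. Esterification of 17 with 2-[bis(2,2,2-trifluoroethoxy)phosphoryl]propanoic acid (DIC, DMAP cat., CH2Cl2) gives the phosphonopropanoate F3. Deprotonation with KHMDS/18-crown-6 (1.0 equiv, THF, −78 °C, so that the more acidic phosphonate and not the butenolide is deprotonated) and addition of acetaldehyde (Still–Gennari olefination) should give the (Z)-2-methylbut-2-enoate 20.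

**Further compounds**
F1 | step 7 | allyl (2Z,6E)-3-{[tert-butyl(dimethyl)silyl]oxy}-9-[(2R,3R)-3-({[tert-butyl(diphenyl)silyl]oxy}methyl)-3-methyloxiran-2-yl]-7-methylnona-2,6-dienoate | C=CCOC(=O)/C=C(\O[Si](C)(C)C(C)(C)C)CC/C=C(\C)CC[C@H]1O[C@]1(C)CO[Si](c1ccccc1)(c1ccccc1)C(C)(C)C
F2 | step 9 | allyl (6E)-9-[(2R,3R)-3-({[tert-butyl(diphenyl)silyl]oxy}methyl)-3-methyloxiran-2-yl]-7-methyl-3-oxo-2-[2-(5-oxo-2,5-dihydrofuran-3-yl)ethyl]non-6-enoate (C2 epimers) | C=CCOC(=O)C(CCC1=CC(=O)OC1)C(=O)CC/C=C(\C)CC[C@H]1O[C@]1(C)CO[Si](c1ccccc1)(c1ccccc1)C(C)(C)C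
F3 | step 12 | (1S,2R,4aS,5R,8aS)-1-({[tert-butyl(diphenyl)silyl]oxy}methyl)-1,4a-dimethyl-6-methylidene-5-[2-(5-oxo-2,5-dihydrofuran-3-yl)ethyl]decahydronaphthalen-2-yl 2-[bis(2,2,2-trifluoroethoxy)phosphoryl]propanoate | C=C1CC[C@H]2[C@@](C)(CC[C@@H](OC(=O)C(C)P(=O)(OCC(F)(F)F)OCC(F)(F)F)[C@]2(C)CO[Si](c3ccccc3)(c3ccccc3)C(C)(C)C)[C@@H]1CCC1=CC(=O)OC1
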